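## The problem

Podocarpusflavone A (27) is a biflavone with no stereocentre. An apigenin unit (unit 1; chromone atoms unprimed, ring B primed) is bonded through C3' of ring B to C8'' of an acacetin unit (unit 2; chromone atoms double-primed, the 4-methoxyphenyl ring triple-primed). The C3'–C8'' axis has three ortho substituents (O4', O7'' and C8a''–O1'') but is not a defined stereoelement, so nothing has to be relayed and the difficulties are regiochemical and chemoselective. The biaryl bond is hindered and resists a late coupling of two flavone halves. Ring A of unit 2 is a phloroglucinol ring whose three oxygens have different fates: the pyranone must close through the oxygen beside the aryl group (O1''), since closure through the other ortho oxygen gives the 6-linked isomer. Of six phenolic oxygens only O4''' stays methylated, so every temporary group must leave under conditions that spare an anisole methyl ether. The chromones are opened by hot hydroxide, an aryl bromide rules out alkyllithium reagents, and a siloxyalkyne is easily hydrolysed. The enabling feature is that C8'' carries the aryl group between the oxygen-bearing carbons C8a'' and C7'', with the third oxygen para to it at C5''. This is the pattern produced when the vinylketene from a 3-alkoxycyclobutenone combines with an aryl ynol ether: ketene oxygen becomes O1'', the alkyne carbons become C8'' and C7'', and the alkoxy group becomes O5''.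

## Retrosynthesis

**27 from 26.** The last cut removes five O–alkyl bonds: four benzyl ethers (O5, O7, O4', O7'') and the ethyl ether at O5''. Benzyl and a chelated ethyl are chosen over methyl because the one ether that must survive is itself a methyl ether. Benzyl ethers ionise under a boron Lewis acid at low temperature, and the O5'' ethyl group is cleaved only because it sits in a chelate with the C4'' carbonyl. The forward step must discriminate between a chelated and an unchelated alkyl aryl ether.

**26 from 25 and 24.** The pyranone of unit 1 is opened at O1–C2 (cyclodehydration) and C2–C3 (Baker–Venkataraman acyl shift), leading back to aryl ester 24. A chalcone route to unit 1 would need an aldehyde on ring B and a hydroxide condensation in the presence of the finished chromone of unit 2. The acyl shift runs with an amide base at low temperature and tolerates that ring. Ester 24 is simply two halves joined by one ester bond.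

**24 from 21 and 23.** The C1'–acyl bond and the acyl–oxygen bond are cut together in a carbonylative ester synthesis from aryl bromide 21 and phenol 23. The bromide is preferred to a pre-installed carboxyl group because it is inert to amide bases, heat, Lewis acid, hydroxide and iodine. It also sits para to O4', far from the hindered axis, so oxidative addition is unimpeded. Phenol 23 comes in one step from 22.

**21 from 19, and 19 from 17 and 18.** The pyranone of unit 2 is cut at O1''–C2'' (oxidative cyclization of chalcone 19) and C2''–C3'' (Claisen–Schmidt condensation of ketone 17 with aldehyde 18). This is shorter than an acylation–rearrangement sequence and uses a cheap aldehyde. Regiochemistry is guaranteed by 17: the acetyl group has an ethyl ether on one side and the only free hydroxyl, next to the aryl group, on the other, so only the 8-aryl flavone can form.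

**17 from 15, and 15 from 12.** The C4a''–C4'' bond is cut (Fries acetylation beside the free hydroxyl of 12), and the O7'' benzyl ether is traced to the silyl ether of 12. The silyl group cannot be carried further, because the hydroxide of step 7 would strip it and leave a phenoxide that later competes in the carbonylation. The exchange is robust because, before acylation, the two oxygens flanking the aryl group are equivalent positions of the ring. Acylation ortho or para to the free hydroxyl, or premature silyl loss, all lead to the same 17 once silicon is replaced by benzyl.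

**12 from 6 and 7 (key disconnection).** Ring A of unit 2 is cut at C8a''–C8'', C6''–C7'' and C4a''–C8a''. The neighbouring cut, a cross-coupling at C3'–C8'', would need a tri-ortho-substituted coupling, a pre-differentiated phloroglucinol halide, and a partner whose own bromide competes. The benzannulation builds the ring with the aryl group in place and delivers the three oxygens as hydroxyl, silyl ether and ethyl ether in one step. The precursors are the commercial four-carbon ketone 7 and alkyne 6. The forward reaction needs one regiochemical event, the orientation of the ynol ether towards the ketene.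

**6 from 3, 3 from 2, 2 from 1.** The ynol C–O bond is cut (oxygen transfer to the acetylide of 3, then O-silylation), then the triple bond (one-carbon homologation of aldehyde 2), then the benzyl ether of 1. The aryl bromide dictates a route to the ynolate that uses only an amide base.

## Roads not taken

**Alternative 1: twofold Baker–Venkataraman acyl shift.** The cut is C2–C3 and C2''–C3'' at once. A biaryl diester A2 carries an acetyl group on each phloroglucinol ring and both aroyl residues as esters; base induces two acyl shifts to the bis(1,3-diketone) A1, and double cyclodehydration and debenzylation follow. As an endgame it is at least as good as the chosen one: both pyranones arise in two operations from one intermediate, about one operation fewer than steps 7, 8 and 10–12, and without a carbonylation. Its weakness is that it solves the easy half. A2 must already contain the hindered C3'–C8'' bond and a ring A of unit 2 in which exactly the hydroxyl beside the aryl group is acylated; the strategy supplies neither. The ester on that hydroxyl is flanked by acetyl and aryl groups, so both its formation and the acyl shift are hindered. The chosen plan sets against the shorter endgame a single step that creates the biaryl-bearing ring and the oxygen differentiation, and it borrows the acyl shift for unit 1 only.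

**Alternative 2: hexadehydro-Diels–Alder cascade.** The cut is C4a''–C8a'' and C7''–C8'' plus the C5''–O bond. Triyne A4 (a siloxy-1,3-diynyl ketone tethered through a Z enol ether to an aryl ynol ether) cyclizes thermally to an aryne, which a carboxylic acid traps to give A3. The gain in complexity is larger than in the chosen key step: both rings of unit 2 close at once with ring B attached, and A3 already carries the carboxyl needed for unit 1, so it is ahead of 21 by a carbonylation and by steps 5–8. Against this, A4 combines an alkynyl enol ether of fixed geometry, a diynone and a siloxyalkyne in one molecule; no short, reliable assembly is evident and each function is labile. The trap must add at C5'' and not at C6'', and the acetate and silyl ether then need further exchange. The chosen plan uses a three-step alkyne and a commercial cyclobutenone, and its regiochemistry rests on simple ynol-ether polarization.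

**Alternative 3: Diels–Alder aromatization that grows ring B.** The cut is C1'–C2' and C5'–C6'. Amino-siloxy diene A6, built on C8'' of a finished unit 2, adds a propiolate ester; loss of the amine aromatizes ring B to give A5. Unit 2 would come from routine phloroacetophenone chemistry, diene polarization places the ester para to the siloxy group, and A5, like A3, already has the carboxyl group in place. The weak point is that the diene must be raised from a C8'' acetyl group. Acylation of a 5,7-dioxygenated flavone at C8'' rather than C6'' is the same differentiation problem in another guise. The diene is also flanked by O7'' and the pyranone oxygen, which slows cycloaddition. The route spends its key step on ring B, the simplest ring of the target, and leaves the phloroglucinol ring to be solved separately. The chosen plan is not shorter after the key step, but it places the three oxygens of ring A unambiguously.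

Key step: step 4

Assumption: the C3'–C8'' axis is treated as configurationally undefined, as in the target structure, so all biaryl intermediates are handled as rotamer or racemic mixtures.

## Route

Step 1
Reactants: 1 5-bromo-2-hydroxybenzaldehyde
Product: 2 2-(benzyloxy)-5-bromobenzaldehyde
Conditions: BnBr, K2CO3, DMF, rt
Reagents that add atoms: benzyl bromide, BrCc1ccccc1
Why: Williamson ether synthesis on the phenoxide; the benzyl ether tolerates amide bases, heat, BF3·OEt2, hydroxide and iodine and leaves with BCl3 at the end.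

Step 2
Reactants: 2 2-(benzyloxy)-5-bromobenzaldehyde
Product: 3 1-(benzyloxy)-4-bromo-2-ethynylbenzene
Conditions: dimethyl (1-diazo-2-oxopropyl)phosphonate, K2CO3, MeOH, 0 °C → rt
Reagents that add atoms: dimethyl (1-diazo-2-oxopropyl)phosphonate, CC(=O)C(=[N+]=[N-])P(=O)(OC)OC
Why: Ohira–Bestmann homologation: methanolysis frees the diazomethylphosphonate anion, which olefinates the aldehyde; loss of N2 and a 1,2-hydrogen shift give the terminal alkyne, and the carbonate conditions leave the aryl bromide alone.

Step 3
Reactants: 3 1-(benzyloxy)-4-bromo-2-ethynylbenzene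
Product: 6 [2-(benzyloxy)-5-bromophenyl]ethynyl triisopropylsilyl ether, via lithium acetylide 4 (not isolated), via lithium ynolate 5 (not isolated)
Conditions: t-BuOOH, LiN(SiMe3)2 (2.3 equiv), THF, −78 → 0 °C; then i-Pr3SiOTf, −78 → 0 °C
Reagents that add atoms: tert-butyl hydroperoxide, CC(C)(C)OO; triisopropylsilyl trifluoromethanesulfonate, CC(C)[Si](OS(=O)(=O)C(F)(F)F)(C(C)C)C(C)C
Why: Electrophilic oxygen transfer from lithium tert-butylperoxide to acetylide 4 (loss of tert-butoxide) gives ynolate 5, which a bulky silyl triflate traps on oxygen; only an amide base is present, so the aryl bromide is not exchanged.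

Step 4
Reactants: 6 [2-(benzyloxy)-5-bromophenyl]ethynyl triisopropylsilyl ether; 7 3-ethoxycyclobut-2-en-1-one
Product: 12 2-[2-(benzyloxy)-5-bromophenyl]-5-ethoxy-3-[(triisopropylsilyl)oxy]phenol, via vinylketene 8 (not isolated), via vinylcyclobutenone 9 (not isolated), via dienylketene 10 (not isolated), via cyclohexadienone 11 (not isolated)
Conditions: toluene, 80 °C then 110 °C, argon
Reagents that add atoms: none
Why: This is a Danheiser benzannulation, the known thermal union of cyclobutenones with siloxyalkynes to give monosilylated resorcinols. Four-electron electrocyclic opening of 7 gives vinylketene 8, whose ketene C=C adds to the triple bond of 6 in a [2+2] cycloaddition (bonds C8a''–C8'' and C6''–C7'') to give 9. A second four-electron opening of 9 gives dienylketene 10, and six-electron electrocyclization (bond C4a''–C8a'') followed by enolization of 11 gives phenol 12. Ring A of unit 2 thus closes by 6π electrocyclic ring closure of an acyclic dienylketene, while the four-membered ring of 9 closes by cycloaddition and opens again. No stereocentre is created: the sp3 carbons of 9 and 11 vanish on ring opening and tautomerization, and the biaryl axis is not a defined stereoelement. The step needs regioselectivity in the [2+2] event: the aryl-bearing alkyne carbon, made nucleophilic by the siloxy oxygen, must bond to the electrophilic ketene carbonyl carbon, and the polarization of the ynol ether secures this, so the aryl group ends between the new hydroxyl and the siloxy group with the ethoxy group para to it. The bulky silyl group should stay on its oxygen, and the bromide and benzyl ether are inert to heat in toluene.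

Step 5
Reactants: 12 2-[2-(benzyloxy)-5-bromophenyl]-5-ethoxy-3-[(triisopropylsilyl)oxy]phenol
Product: 15 1-{3-[2-(benzyloxy)-5-bromophenyl]-6-ethoxy-2-hydroxy-4-[(triisopropylsilyl)oxy]phenyl}ethan-1-one, via aryl acetate 13 (not isolated), via difluoroboron chelate 14 (not isolated)
Conditions: Ac2O, BF3·OEt2, CH2Cl2, 0 °C → rt; aq. NaOAc work-up
Reagents that add atoms: acetic anhydride, CC(=O)OC(C)=O
Why: O-Acetylation followed by Fries rearrangement on a strongly activated ring; the acyl group should settle ortho to the hydroxyl because the product is held as chelate 14, which also deactivates the ring against a second acylation. Any para-acylated or desilylated material converges to the same compound in step 6.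

Step 6
Reactants: 15 1-{3-[2-(benzyloxy)-5-bromophenyl]-6-ethoxy-2-hydroxy-4-[(triisopropylsilyl)oxy]phenyl}ethan-1-one
Product: 17 1-{4-(benzyloxy)-3-[2-(benzyloxy)-5-bromophenyl]-6-ethoxy-2-hydroxyphenyl}ethan-1-one, via dihydroxy ketone 16 (not isolated)
Conditions: CsF, BnBr (1.1 equiv), DMF, rt
Reagents that add atoms: benzyl bromide, BrCc1ccccc1
Why: Desilylative Williamson alkylation: fluoride cleaves the Si–O bond and the freed phenoxide para to the acetyl group is benzylated, while the hydroxyl hydrogen-bonded to the carbonyl stays free, as in selective 4-O-alkylation of 2,4-dihydroxyacetophenones.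

Step 7
Reactants: 17 1-{4-(benzyloxy)-3-[2-(benzyloxy)-5-bromophenyl]-6-ethoxy-2-hydroxyphenyl}ethan-1-one; 18 4-methoxybenzaldehyde
Product: 19 (E)-1-{4-(benzyloxy)-3-[2-(benzyloxy)-5-bromophenyl]-6-ethoxy-2-hydroxyphenyl}-3-(4-methoxyphenyl)prop-2-en-1-one
Conditions: KOH, EtOH/THF, rt
Reagents that add atoms: none
Why: Claisen–Schmidt condensation of a 2-hydroxy-4,6-dialkoxyacetophenone with a non-enolizable aldehyde; dehydration of the aldol gives the conjugated E alkene under thermodynamic control.

Step 8
Reactants: 19 (E)-1-{4-(benzyloxy)-3-[2-(benzyloxy)-5-bromophenyl]-6-ethoxy-2-hydroxyphenyl}-3-(4-methoxyphenyl)prop-2-en-1-one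
Product: 21 7-(benzyloxy)-8-[2-(benzyloxy)-5-bromophenyl]-5-ethoxy-2-(4-methoxyphenyl)-4H-chromen-4-one, via flavanone 20 (not isolated)
Conditions: I2 (10 mol %), DMSO, 120 °C
Reagents that add atoms: none
Why: Iodine-catalysed oxidative cyclization of a 2'-hydroxychalcone: oxa-Michael closure to flavanone 20, alpha-iodination and loss of HI, with DMSO as terminal oxidant; only the hydroxyl beside the aryl group is free, so the 8-aryl flavone is the sole possible regioisomer.

Step 9
Reactants: 22 1-(2,4,6-trihydroxyphenyl)ethan-1-one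
Product: 23 1-[2,4-bis(benzyloxy)-6-hydroxyphenyl]ethan-1-one
Conditions: BnBr (2.1 equiv), K2CO3, DMF, rt
Reagents that add atoms: benzyl bromide, BrCc1ccccc1
Why: Williamson ether synthesis that stops at the dibenzyl ether because the last hydroxyl is hydrogen-bonded to the acetyl carbonyl and is the least nucleophilic.

Step 10
Reactants: 21 7-(benzyloxy)-8-[2-(benzyloxy)-5-bromophenyl]-5-ethoxy-2-(4-methoxyphenyl)-4H-chromen-4-one; 23 1-[2,4-bis(benzyloxy)-6-hydroxyphenyl]ethan-1-one
Product: 24 2-acetyl-3,5-bis(benzyloxy)phenyl 4-(benzyloxy)-3-[7-(benzyloxy)-5-ethoxy-2-(4-methoxyphenyl)-4-oxo-4H-chromen-8-yl]benzoate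
Conditions: CO (1 atm), Pd(OAc)2 (5 mol %), Xantphos, Et3N, toluene, 100 °C
Reagents that add atoms: carbon monoxide, [C-]#[O+]
Why: Palladium-catalysed aryloxycarbonylation: zerovalent palladium adds to the unhindered aryl bromide, CO inserts, and the acylpalladium species is captured by the phenoxide of 23; Et3N is too weak to enolize the methyl ketone, so the ester should be isolable.

Step 11
Reactants: 24 2-acetyl-3,5-bis(benzyloxy)phenyl 4-(benzyloxy)-3-[7-(benzyloxy)-5-ethoxy-2-(4-methoxyphenyl)-4-oxo-4H-chromen-8-yl]benzoate
Product: 25 1-[2,4-bis(benzyloxy)-6-hydroxyphenyl]-3-{4-(benzyloxy)-3-[7-(benzyloxy)-5-ethoxy-2-(4-methoxyphenyl)-4-oxo-4H-chromen-8-yl]phenyl}propane-1,3-dione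
Conditions: LiN(SiMe3)2 (3 equiv), THF, −78 → −10 °C; aq. NH4Cl
Reagents that add atoms: none
Why: Baker–Venkataraman rearrangement: the methyl ketone enolate attacks the neighbouring ester carbonyl through a six-membered transition state and the phenoxide is expelled; the non-nucleophilic base at low temperature should leave the chromone of unit 2 intact.

Step 12
Reactants: 25 1-[2,4-bis(benzyloxy)-6-hydroxyphenyl]-3-{4-(benzyloxy)-3-[7-(benzyloxy)-5-ethoxy-2-(4-methoxyphenyl)-4-oxo-4H-chromen-8-yl]phenyl}propane-1,3-dione
Product: 26 5,7-bis(benzyloxy)-2-{4-(benzyloxy)-3-[7-(benzyloxy)-5-ethoxy-2-(4-methoxyphenyl)-4-oxo-4H-chromen-8-yl]phenyl}-4H-chromen-4-one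
Conditions: p-TsOH·H2O (cat.), toluene, 90 °C
Reagents that add atoms: none
Why: Acid-catalysed cyclodehydration of an ortho-hydroxyaryl 1,3-diketone (hemiketal formation, then loss of water) closes the pyranone of unit 1 through the only free hydroxyl.

Step 13
Reactants: 26 5,7-bis(benzyloxy)-2-{4-(benzyloxy)-3-[7-(benzyloxy)-5-ethoxy-2-(4-methoxyphenyl)-4-oxo-4H-chromen-8-yl]phenyl}-4H-chromen-4-one
Product: 27 podocarpusflavone A, 8-[5-(5,7-dihydroxy-4-oxo-4H-chromen-2-yl)-2-hydroxyphenyl]-5,7-dihydroxy-2-(4-methoxyphenyl)-4H-chromen-4-one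
Conditions: BCl3 (excess), C6HMe5, CH2Cl2, −78 → 0 °C → rt; MeOH
Reagents that add atoms: none
Why: Lewis-acid dealkylation: the benzyl ethers ionise at low temperature and the cation is captured by pentamethylbenzene; on warming the O5'' ethyl ether, held in a boron chelate with the C4'' carbonyl, is cleaved by chloride, and the unchelated anisole methyl ether should remain.

## Compound list

1 | 5-bromo-2-hydroxybenzaldehyde | O=Cc1cc(Br)ccc1O | starting material
2 | 2-(benzyloxy)-5-bromobenzaldehyde | O=Cc1cc(Br)ccc1OCc1ccccc1 | intermediate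
3 | 1-(benzyloxy)-4-bromo-2-ethynylbenzene | C#Cc1cc(Br)ccc1OCc1ccccc1 | intermediate
4 | lithium [2-(benzyloxy)-5-bromophenyl]acetylide | [Li]C#Cc1cc(Br)ccc1OCc1ccccc1 | intermediate
5 | lithium 2-[2-(benzyloxy)-5-bromophenyl]ethyn-1-olate | [Li]OC#Cc1cc(Br)ccc1OCc1ccccc1 | intermediate
6 | [2-(benzyloxy)-5-bromophenyl]ethynyl triisopropylsilyl ether | CC(C)[Si](C(C)C)(C(C)C)OC#Cc1cc(Br)ccc1OCc1ccccc1 | intermediate
7 | 3-ethoxycyclobut-2-en-1-one | CCOC1=CC(=O)C1 | starting material
8 | 3-ethoxybuta-1,3-dien-1-one | C=C(OCC)C=C=O | intermediate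
9 | 2-[2-(benzyloxy)-5-bromophenyl]-4-(1-ethoxyethenyl)-3-[(triisopropylsilyl)oxy]cyclobut-2-en-1-one (racemic) | C=C(OCC)C1C(=O)C(c2cc(Br)ccc2OCc2ccccc2)=C1O[Si](C(C)C)(C(C)C)C(C)C | intermediate
10 | (3E)-2-[2-(benzyloxy)-5-bromophenyl]-5-ethoxy-3-[(triisopropylsilyl)oxy]hexa-1,3,5-trien-1-one | C=C(OCC)/C=C(O[Si](C(C)C)(C(C)C)C(C)C)\C(=C=O)c1cc(Br)ccc1OCc1ccccc1 | intermediate
11 | 2-[2-(benzyloxy)-5-bromophenyl]-5-ethoxy-3-[(triisopropylsilyl)oxy]cyclohexa-2,4-dien-1-one | O=C1CC(OCC)=CC(O[Si](C(C)C)(C(C)C)C(C)C)=C1c1cc(Br)ccc1OCc1ccccc1 | intermediate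
12 | 2-[2-(benzyloxy)-5-bromophenyl]-5-ethoxy-3-[(triisopropylsilyl)oxy]phenol | Oc1cc(OCC)cc(O[Si](C(C)C)(C(C)C)C(C)C)c1-c1cc(Br)ccc1OCc1ccccc1 | intermediate
13 | 2-[2-(benzyloxy)-5-bromophenyl]-5-ethoxy-3-[(triisopropylsilyl)oxy]phenyl acetate | CC(=O)Oc1cc(OCC)cc(O[Si](C(C)C)(C(C)C)C(C)C)c1-c1cc(Br)ccc1OCc1ccccc1 | intermediate
14 | O,O-difluoroboron chelate of ketone 15 (2,2-difluoro-4-methyl-1,3,2-benzodioxaborinine carrying the ring substituents of 15) | CC1=[O+][B-](F)(F)Oc2c(-c3cc(Br)ccc3OCc3ccccc3)c(O[Si](C(C)C)(C(C)C)C(C)C)cc(OCC)c12 | intermediate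
15 | 1-{3-[2-(benzyloxy)-5-bromophenyl]-6-ethoxy-2-hydroxy-4-[(triisopropylsilyl)oxy]phenyl}ethan-1-one | CC(=O)c1c(OCC)cc(O[Si](C(C)C)(C(C)C)C(C)C)c(-c2cc(Br)ccc2OCc2ccccc2)c1O | intermediate
16 | 1-{3-[2-(benzyloxy)-5-bromophenyl]-6-ethoxy-2,4-dihydroxyphenyl}ethan-1-one (present in step 6 as its cesium 4-phenoxide) | CC(=O)c1c(OCC)cc(O)c(-c2cc(Br)ccc2OCc2ccccc2)c1O | intermediate
17 | 1-{4-(benzyloxy)-3-[2-(benzyloxy)-5-bromophenyl]-6-ethoxy-2-hydroxyphenyl}ethan-1-one | CC(=O)c1c(OCC)cc(OCc2ccccc2)c(-c2cc(Br)ccc2OCc2ccccc2)c1O | intermediate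
18 | 4-methoxybenzaldehyde | COc1ccc(C=O)cc1 | starting material
19 | (E)-1-{4-(benzyloxy)-3-[2-(benzyloxy)-5-bromophenyl]-6-ethoxy-2-hydroxyphenyl}-3-(4-methoxyphenyl)prop-2-en-1-one | COc1ccc(/C=C/C(=O)c2c(OCC)cc(OCc3ccccc3)c(-c3cc(Br)ccc3OCc3ccccc3)c2O)cc1 | intermediate
20 | 7-(benzyloxy)-8-[2-(benzyloxy)-5-bromophenyl]-5-ethoxy-2-(4-methoxyphenyl)chroman-4-one (racemic) | COc1ccc(cc1)C1CC(=O)c2c(OCC)cc(OCc3ccccc3)c(-c3cc(Br)ccc3OCc3ccccc3)c2O1 | intermediate
21 | 7-(benzyloxy)-8-[2-(benzyloxy)-5-bromophenyl]-5-ethoxy-2-(4-methoxyphenyl)-4H-chromen-4-one | COc1ccc(cc1)-c1cc(=O)c2c(OCC)cc(OCc3ccccc3)c(-c3cc(Br)ccc3OCc3ccccc3)c2o1 | intermediate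
22 | 1-(2,4,6-trihydroxyphenyl)ethan-1-one | CC(=O)c1c(O)cc(O)cc1O | starting material
23 | 1-[2,4-bis(benzyloxy)-6-hydroxyphenyl]ethan-1-one | CC(=O)c1c(O)cc(OCc2ccccc2)cc1OCc1ccccc1 | intermediate
24 | 2-acetyl-3,5-bis(benzyloxy)phenyl 4-(benzyloxy)-3-[7-(benzyloxy)-5-ethoxy-2-(4-methoxyphenyl)-4-oxo-4H-chromen-8-yl]benzoate | CC(=O)c1c(OC(=O)c2ccc(OCc3ccccc3)c(c2)-c2c(OCc3ccccc3)cc(OCC)c3c(=O)cc(oc23)-c2ccc(OC)cc2)cc(OCc2ccccc2)cc1OCc1ccccc1 | intermediate
25 | 1-[2,4-bis(benzyloxy)-6-hydroxyphenyl]-3-{4-(benzyloxy)-3-[7-(benzyloxy)-5-ethoxy-2-(4-methoxyphenyl)-4-oxo-4H-chromen-8-yl]phenyl}propane-1,3-dione | O=C(CC(=O)c1ccc(OCc2ccccc2)c(c1)-c1c(OCc2ccccc2)cc(OCC)c2c(=O)cc(oc12)-c1ccc(OC)cc1)c1c(O)cc(OCc2ccccc2)cc1OCc1ccccc1 | intermediate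
26 | 5,7-bis(benzyloxy)-2-{4-(benzyloxy)-3-[7-(benzyloxy)-5-ethoxy-2-(4-methoxyphenyl)-4-oxo-4H-chromen-8-yl]phenyl}-4H-chromen-4-one | COc1ccc(cc1)-c1cc(=O)c2c(OCC)cc(OCc3ccccc3)c(-c3cc(-c4cc(=O)c5c(OCc6ccccc6)cc(OCc6ccccc6)cc5o4)ccc3OCc3ccccc3)c2o1 | intermediate
27 | podocarpusflavone A, 8-[5-(5,7-dihydroxy-4-oxo-4H-chromen-2-yl)-2-hydroxyphenyl]-5,7-dihydroxy-2-(4-methoxyphenyl)-4H-chromen-4-one | COc1ccc(-c2cc(=O)c3c(O)cc(O)c(-c4cc(-c5cc(=O)c6c(O)cc(O)cc6o5)ccc4O)c3o2)cc1 | target

## Step count and least certain steps

Total steps: 13. Longest linear sequence: 12 (steps 1–8 and 10–13, from 1); step 9 is a one-step branch from 22.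

**Step 4 (key step).** The donor-substituted cyclobutenone 7 may open more slowly than 6 is lost through hydrolysis or a 1,3-silyl shift to a silylketene. Vinylketene 8 may also dimerize or acylate the product phenol. The fallback gives up the benzannulation and accepts a hindered cross-coupling. It sets out from 22: mono-benzylation at the para hydroxyl (BnBr, K2CO3) gives 1-[4-(benzyloxy)-2,6-dihydroxyphenyl]ethan-1-one F1, and mono-ethylation (EtI, K2CO3) gives 1-[4-(benzyloxy)-2-ethoxy-6-hydroxyphenyl]ethan-1-one F2. Iodination ortho to the free hydroxyl (N-iodosuccinimide) gives 1-[4-(benzyloxy)-6-ethoxy-2-hydroxy-3-iodophenyl]ethan-1-one F3. Suzuki–Miyaura coupling with the commercially offered [2-(benzyloxy)-5-bromophenyl]boronic acid F4 (Pd(PPh3)4, Na2CO3, DME/H2O) rejoins the route at 17. This is shorter on paper, but it depends on two statistical mono-alkylations, a regioselective iodination, and a tri-ortho-substituted coupling in which the iodide of F3 must react before the bromide of F4.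

**Step 3.** Oxygen transfer to an aryl acetylide may be sluggish, and the aryl siloxyalkyne may hydrolyse during isolation. The fallback sets out from 3 and reaches the ynolate by sulfonate cleavage. PhI(OH)OTs converts 3 into {[2-(benzyloxy)-5-bromophenyl]ethynyl}(phenyl)iodonium 4-methylbenzenesulfonate F5. Catalytic CuOTf in MeCN collapses this to [2-(benzyloxy)-5-bromophenyl]ethynyl 4-methylbenzenesulfonate F6. MeLi at −78 °C attacks sulfur and releases ynolate 5, which is silylated as before to return at 6. Bromine–lithium exchange with MeLi is slow at this temperature.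

**Step 5.** Double acylation of the electron-rich ring or cleavage of the ring-B benzyl ether by the Lewis acid would lower the return. Acylation para to the hydroxyl and silyl loss are harmless, because step 6 corrects them. The fallback sets out from 12: fluoride (tetrabutylammonium fluoride, THF) gives the symmetrical 2-[2-(benzyloxy)-5-bromophenyl]-5-ethoxybenzene-1,3-diol F7, whose two open positions are equivalent. Houben–Hoesch acylation (MeCN, ZnCl2, HCl, then aqueous hydrolysis) gives 16, now isolated, and selective benzylation (BnBr, K2CO3) returns at 17.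

**Step 10.** Capture of the acylpalladium intermediate by a hydrogen-bonded, ortho-substituted phenol may be slow, so that reduction of the bromide or non-carbonylative C–O coupling competes. The fallback sets out from 21 and separates the two bond formations. Hydroxycarbonylation (CO, H2O, Pd(OAc)2, Xantphos, Et3N, dioxane) gives 4-(benzyloxy)-3-[7-(benzyloxy)-5-ethoxy-2-(4-methoxyphenyl)-4-oxo-4H-chromen-8-yl]benzoic acid F8. Steglich esterification with 23 (carbodiimide, 4-dimethylaminopyridine) returns at 24.

**Step 13.** Cleavage of the chelated ethyl ether is slower than that of a methyl ether and may stay incomplete, forcing it may start to remove the anisole methyl group, and slow cation scavenging could lead to C-benzylation of the electron-rich rings. The fallback sets out from 26 and removes the benzyl groups without a Lewis acid. Hydrogenolysis (H2, Pd/C, THF/MeOH) gives 8-[5-(5,7-dihydroxy-4-oxo-4H-chromen-2-yl)-2-hydroxyphenyl]-5-ethoxy-7-hydroxy-2-(4-methoxyphenyl)-4H-chromen-4-one F9, in which the only alkyl ethers left are the chelated ethyl and the anisole methyl. Chelation-specific de-ethylation (AlCl3, MeCN, warm) then arrives at 27.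

## Further compounds

F1 | step 4 | 1-[4-(benzyloxy)-2,6-dihydroxyphenyl]ethan-1-one | CC(=O)c1c(O)cc(OCc2ccccc2)cc1O
F2 | step 4 | 1-[4-(benzyloxy)-2-ethoxy-6-hydroxyphenyl]ethan-1-one | CC(=O)c1c(O)cc(OCc2ccccc2)cc1OCC
F3 | step 4 | 1-[4-(benzyloxy)-6-ethoxy-2-hydroxy-3-iodophenyl]ethan-1-one | CC(=O)c1c(OCC)cc(OCc2ccccc2)c(I)c1O
F4 | step 4 | [2-(benzyloxy)-5-bromophenyl]boronic acid | OB(O)c1cc(Br)ccc1OCc1ccccc1
F5 | step 3 | {[2-(benzyloxy)-5-bromophenyl]ethynyl}(phenyl)iodonium 4-methylbenzenesulfonate | Cc1ccc(cc1)S(=O)(=O)[O-].Brc1ccc(OCc2ccccc2)c(c1)C#C[I+]c1ccccc1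
F6 | step 3 | [2-(benzyloxy)-5-bromophenyl]ethynyl 4-methylbenzenesulfonate | Cc1ccc(cc1)S(=O)(=O)OC#Cc1cc(Br)ccc1OCc1ccccc1
F7 | step 5 | 2-[2-(benzyloxy)-5-bromophenyl]-5-ethoxybenzene-1,3-diol | Oc1cc(OCC)cc(O)c1-c1cc(Br)ccc1OCc1ccccc1
F8 | step 10 | 4-(benzyloxy)-3-[7-(benzyloxy)-5-ethoxy-2-(4-methoxyphenyl)-4-oxo-4H-chromen-8-yl]benzoic acid | OC(=O)c1ccc(OCc2ccccc2)c(c1)-c1c(OCc2ccccc2)cc(OCC)c2c(=O)cc(oc12)-c1ccc(OC)cc1
F9 | step 13 | 8-[5-(5,7-dihydroxy-4-oxo-4H-chromen-2-yl)-2-hydroxyphenyl]-5-ethoxy-7-hydroxy-2-(4-methoxyphenyl)-4H-chromen-4-one | COc1ccc(cc1)-c1cc(=O)c2c(OCC)cc(O)c(-c3cc(-c4cc(=O)c5c(O)cc(O)cc5o4)ccc3O)c2o1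
A1 | alternative 1 | 1-[2,4-bis(benzyloxy)-6-hydroxyphenyl]-3-{4-(benzyloxy)-3-[4,6-bis(benzyloxy)-2-hydroxy-3-[3-(4-methoxyphenyl)-3-oxopropanoyl]phenyl]phenyl}propane-1,3-dione | Oc1cc(OCc2ccccc2)cc(OCc2ccccc2)c1C(=O)CC(=O)c1ccc(OCc2ccccc2)c(-c2c(OCc3ccccc3)cc(OCc3ccccc3)c(C(=O)CC(=O)c3ccc(OC)cc3)c2O)c1
A2 | alternative 1 | 2-acetyl-3,5-bis(benzyloxy)phenyl 3-{3-acetyl-4,6-bis(benzyloxy)-2-[(4-methoxybenzoyl)oxy]phenyl}-4-(benzyloxy)benzoate | CC(=O)c1c(OCc2ccccc2)cc(OCc2ccccc2)cc1OC(=O)c1ccc(OCc2ccccc2)c(-c2c(OCc3ccccc3)cc(OCc3ccccc3)c(C(C)=O)c2OC(=O)c2ccc(OC)cc2)c1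
A3 | alternative 2 | methyl 3-[5-acetoxy-2-(4-methoxyphenyl)-4-oxo-7-[(triisopropylsilyl)oxy]-4H-chromen-8-yl]-4-(benzyloxy)benzoate | COc1ccc(cc1)-c1cc(=O)c2c(OC(C)=O)cc(O[Si](C(C)C)(C(C)C)C(C)C)c(-c3cc(C(=O)OC)ccc3OCc3ccccc3)c2o1
A4 | alternative 2 | methyl 4-(benzyloxy)-3-[({(1Z)-1-(4-methoxyphenyl)-3-oxo-7-[(triisopropylsilyl)oxy]hept-1-ene-4,6-diyn-1-yl}oxy)ethynyl]benzoate | COC(=O)c1ccc(OCc2ccccc2)c(c1)C#CO/C(=C\C(=O)C#CC#CO[Si](C(C)C)(C(C)C)C(C)C)c1ccc(OC)cc1
A5 | alternative 3 | methyl 3-[5,7-bis(benzyloxy)-2-(4-methoxyphenyl)-4-oxo-4H-chromen-8-yl]-4-[(tert-butyldimethylsilyl)oxy]benzoate | COC(=O)c1ccc(O[Si](C)(C)C(C)(C)C)c(-c2c(OCc3ccccc3)cc(OCc3ccccc3)c3c(=O)cc(-c4ccc(OC)cc4)oc23)c1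
A6 | alternative 3 | 5,7-bis(benzyloxy)-8-{(1E)-3-[(tert-butyldimethylsilyl)oxy]-1-(dimethylamino)buta-1,3-dien-2-yl}-2-(4-methoxyphenyl)-4H-chromen-4-one | CN(C)/C=C(\c1c(OCc2ccccc2)cc(OCc2ccccc2)c2c(=O)cc(-c3ccc(OC)cc3)oc12)C(=C)O[Si](C)(C)C(C)(C)C
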